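**Plan**
Rings: A = methoxy ring, B = para-phenylene, C = hydroxy ring (C1 carries the bridge to ring B, C3 the OH, C4 the O to ring D), D = meta-phenylene. The target is an achiral 20-membered cyclophane, so no stereocentre has to be set.
Cuts, in retrosynthetic order: C3–OH of ring C back to C3–CHO (Baeyer–Villiger); the bond from the bridge CH2 to C1 of ring C, which opens the macrocycle; O(ring D)–C4(ring C) by SNAr; the A–D ethano bridge by Wittig and H2; O(ring B)–C3(ring A) by Ullmann coupling.
Enabling feature: the bridge CH2 is a primary homobenzylic carbon para to the ether O of ring B, which is a phloretic acid side chain minus CO2. C1 of ring C lies para to the ether O at C4 and meta to C3. This is the substitution pattern of 2-fluoro-5-iodobenzaldehyde, in which CHO activates F, stands in for OH, and iodine marks C1.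
Forward order: A–B ether, then the A–D bridge, then the D–C ether. This gives the open chain B–A–D–C carrying an N-acyloxyphthalimide at one end and an aryl iodide at the other.
A nickel-electrocatalytic decarboxylative arylation then closes the ring. CO2 and phthalimide leave in that event, and the formyl helper becomes the OH in the last step.

Key step: step 8

Remark: stilbene 6 is carried as an E/Z mixture, because both isomers give the same bibenzyl 7.

**Step 1**
Reactants: 1 methyl 3-(4-hydroxyphenyl)propanoate; 2 3-bromo-4-methoxybenzaldehyde
Product: 3 methyl 3-[4-(5-formyl-2-methoxyphenoxy)phenyl]propanoate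
Conditions: CuI (10 mol %), N,N-dimethylglycine hydrochloride (30 mol %), Cs2CO3, dry 1,4-dioxane, 90 °C, N2
Reagents that add atoms: none
Why: Ullmann-type diaryl ether synthesis with amino-acid-ligated monovalent copper, in which the unhindered phenoxide of 1 replaces bromide at C3 of ring A while formyl and ester groups are inert to Cs2CO3 in dry dioxane.

**Step 2**
Reactants: 4 [3-(benzyloxy)phenyl]methanol
Product: 5 [3-(benzyloxy)benzyl]triphenylphosphonium bromide
Conditions: Ph3P·HBr, MeCN, reflux
Reagents that add atoms: triphenylphosphine hydrobromide, [Br-].c1ccc(cc1)[PH+](c1ccccc1)c1ccccc1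
Why: Direct phosphonium salt formation from a benzylic alcohol by displacement of the protonated hydroxyl with PPh3, a weakly acidic method that aryl benzyl ethers tolerate.

**Step 3**
Reactants: 3 methyl 3-[4-(5-formyl-2-methoxyphenoxy)phenyl]propanoate; 5 [3-(benzyloxy)benzyl]triphenylphosphonium bromide
Product: 6 methyl 3-[4-(5-{2-[3-(benzyloxy)phenyl]ethenyl}-2-methoxyphenoxy)phenyl]propanoate (E/Z mixture)
Conditions: K2CO3, 18-crown-6 (cat.), CH2Cl2, reflux
Reagents that add atoms: none
Why: Wittig olefination of an aryl aldehyde with a semi-stabilised benzylic ylide under solid–liquid phase-transfer conditions that spare the methyl ester, and the alkene geometry is irrelevant because the double bond is saturated next.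

**Step 4**
Reactants: 6 stilbene benzyl ether (E/Z mixture)
Product: 7 methyl 3-[4-(5-[2-(3-hydroxyphenyl)ethyl]-2-methoxyphenoxy)phenyl]propanoate
Conditions: H2 (1 atm), 10% Pd/C, EtOAc–MeOH, rt
Reagents that add atoms: none
Why: Catalytic hydrogenation saturates the stilbene and hydrogenolyses the benzyl ether in one operation, and it is placed before iodine enters the molecule so that no dehalogenation can occur.

**Step 5**
Reactants: 7 ring D phenol; 8 2-fluoro-5-iodobenzaldehyde
Product: 9 methyl 3-{4-[5-(2-{3-[2-formyl-4-iodophenoxy]phenyl}ethyl)-2-methoxyphenoxy]phenyl}propanoate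
Conditions: K2CO3, DMF, 110 °C
Reagents that add atoms: none
Why: Nucleophilic aromatic substitution by addition–elimination, in which the ortho formyl group stabilises the Meisenheimer adduct at the C–F carbon, while the iodine sits meta to that formyl group, is not activated and stays in place.

**Step 6**
Reactants: 9 methyl ester
Product: 10 3-{4-[5-(2-{3-[2-formyl-4-iodophenoxy]phenyl}ethyl)-2-methoxyphenoxy]phenyl}propanoic acid
Conditions: LiOH·H2O, THF–H2O, rt; then 1 M HCl
Reagents that add atoms: lithium hydroxide, [Li+].[OH-]
Why: Ordinary saponification by acyl–oxygen cleavage, in which the non-enolisable aryl aldehyde and the aryl iodide are inert to dilute LiOH at room temperature.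

**Step 7**
Reactants: 10 carboxylic acid
Product: 11 1,3-dioxoisoindolin-2-yl 3-{4-[5-(2-{3-[2-formyl-4-iodophenoxy]phenyl}ethyl)-2-methoxyphenoxy]phenyl}propanoate (redox-active ester)
Conditions: N-hydroxyphthalimide, DIC, DMAP (cat.), CH2Cl2, rt
Reagents that add atoms: N-hydroxyphthalimide, O=C1c2ccccc2C(=O)N1O
Why: Steglich-type carbodiimide esterification installs the electron-accepting phthalimide ester that later triggers decarboxylation, and no other group in 10 is acylated.

**Step 8**
Reactants: 11 redox-active ester with aryl iodide terminus
Product: 12 macrocyclic aldehyde (the 20-membered ring of pakyonol with CHO in place of the OH at C3 of ring C)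
Conditions: NiCl2·6H2O (30 mol %), 2,2'-bipyridine (30 mol %), AgNO3 (20 mol %, plated on the cathode in situ), LiCl, DMF, Mg(+)/RVC(−), undivided cell, constant current matched to syringe-pump addition of 11 (final ca. 2 mM), rt, Ar
Reagents that add atoms: none
Why: Proposed new method: cathodically generated zerovalent nickel–bipyridine inserts into the carbon–iodine bond at C1 of ring C, single-electron transfer (from monovalent nickel or the silver-coated cathode) to the phthalimide ester then expels phthalimide anion and CO2 to leave the primary 2-arylethyl radical on the ring B side chain, this radical is captured by the divalent aryl-nickel centre of the same molecule, and reductive elimination from trivalent nickel forges the CH2–C1 bond. The closest known reaction type is the intermolecular nickel-electrocatalytic decarboxylative arylation of primary redox-active esters with aryl iodides, which makes the same primary alkyl–aryl bond but has not been shown as an end-to-end macrocyclisation of a cyclophane chain. The single ring closed is the 20-membered macrocycle, formed head-to-tail through a 21-membered nickelacycle that contracts on reductive elimination, so no exo/endo question arises and the only geometric demand is that the two termini meet, which the two bent diaryl ether oxygens and the meta-linked rings A and D favour. No stereocentre is created. The step needs intramolecular capture to win over oligomerisation, hydrogen abstraction from solvent and hydrodeiodination: syringe-pump addition into a standing pool of reduced catalyst keeps the substrate concentration minimal and lets the fast insertion into the unhindered aryl iodide (H at both C2 and C6) precede ester reduction, and the 1,2-aryl shift open to a 2-arylethyl radical is degenerate here and cannot scramble the bridge. Chemoselectivity rests on potentials: the ester and the nickel complex are reduced several hundred millivolts before an aryl aldehyde, so the formyl group at C3 should pass untouched if the current is matched to the addition rate.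

**Step 9**
Reactants: 12 macrocyclic aldehyde
Product: 14 pakyonol, via aryl formate 13 (not isolated)
Conditions: mCPBA, CH2Cl2, 0 °C to rt; aqueous wash, then K2CO3 (cat.), MeOH, rt
Reagents that add atoms: mCPBA (3-chloroperoxybenzoic acid), O=C(OO)c1cccc(Cl)c1
Why: Baeyer–Villiger oxidation, in which ring C, made electron-rich by the ortho aryloxy oxygen, migrates from the Criegee adduct in preference to hydride, and the resulting formate is removed by transesterification without touching the methyl ether of ring A.

**Compound list**
1 | methyl 3-(4-hydroxyphenyl)propanoate | COC(=O)CCc1ccc(O)cc1 | starting material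
2 | 3-bromo-4-methoxybenzaldehyde | COc1ccc(C=O)cc1Br | starting material
3 | methyl 3-[4-(5-formyl-2-methoxyphenoxy)phenyl]propanoate | COC(=O)CCc1ccc(Oc2cc(C=O)ccc2OC)cc1 | intermediate
4 | [3-(benzyloxy)phenyl]methanol | OCc1cccc(OCc2ccccc2)c1 | starting material
5 | [3-(benzyloxy)benzyl]triphenylphosphonium bromide | [Br-].C(c1cccc(OCc2ccccc2)c1)[P+](c1ccccc1)(c1ccccc1)c1ccccc1 | intermediate
6 | methyl 3-[4-(5-{2-[3-(benzyloxy)phenyl]ethenyl}-2-methoxyphenoxy)phenyl]propanoate, E/Z mixture | COC(=O)CCc1ccc(Oc2cc(C=Cc3cccc(OCc4ccccc4)c3)ccc2OC)cc1 | intermediate
7 | methyl 3-[4-(5-[2-(3-hydroxyphenyl)ethyl]-2-methoxyphenoxy)phenyl]propanoate | COC(=O)CCc1ccc(Oc2cc(CCc3cccc(O)c3)ccc2OC)cc1 | intermediate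
8 | 2-fluoro-5-iodobenzaldehyde | O=Cc1cc(I)ccc1F | starting material
9 | methyl 3-{4-[5-(2-{3-[2-formyl-4-iodophenoxy]phenyl}ethyl)-2-methoxyphenoxy]phenyl}propanoate | COC(=O)CCc1ccc(Oc2cc(CCc3cccc(Oc4ccc(I)cc4C=O)c3)ccc2OC)cc1 | intermediate
10 | 3-{4-[5-(2-{3-[2-formyl-4-iodophenoxy]phenyl}ethyl)-2-methoxyphenoxy]phenyl}propanoic acid | OC(=O)CCc1ccc(Oc2cc(CCc3cccc(Oc4ccc(I)cc4C=O)c3)ccc2OC)cc1 | intermediate
11 | 1,3-dioxoisoindolin-2-yl ester of acid 10 (redox-active ester) | O=C(CCc1ccc(Oc2cc(CCc3cccc(Oc4ccc(I)cc4C=O)c3)ccc2OC)cc1)ON1C(=O)c2ccccc2C1=O | intermediate
12 | macrocyclic aldehyde (pakyonol ring with CHO at C3 of ring C) | COc1ccc2cc1Oc1ccc(cc1)CCc1ccc(c(C=O)c1)Oc1cccc(c1)CC2 | intermediate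
13 | pakyonol O-formate (formyloxy group at C3 of ring C) | COc1ccc2cc1Oc1ccc(cc1)CCc1ccc(c(OC=O)c1)Oc1cccc(c1)CC2 | intermediate
14 | pakyonol | COc1ccc2cc1Oc1ccc(cc1)CCc1ccc(c(O)c1)Oc1cccc(c1)CC2 | target

**Total step count:** 9. **Longest linear sequence:** 8 (steps 1, 3, 4, 5, 6, 7, 8, 9).

**Steps most likely to fail**

Step 8 (Proposed new method). The alkyl radical may abstract hydrogen from the solvent before it reaches the metal. It may instead be captured by the aryl-nickel end of another chain, which gives oligomers. The iodide may be reduced away, or the formyl group may be reduced at the cathode if the potential drifts.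

Step 9. Hydride migration in the Criegee adduct would lead to the carboxylic acid, and slow oxidation would allow side attack on the electron-rich rings. Either process may erode the conversion of CHO into OH. The fallback sets out from 12 and removes the migrating hydrogen. Grignard addition (MeMgBr, THF, −78 °C) should give the racemic macrocyclic 1-arylethanol F1. Benzylic oxidation (MnO2, CH2Cl2) should give the macrocyclic aryl methyl ketone F2. In the Baeyer–Villiger oxidation of F2 (mCPBA, cat. TFA, CH2Cl2), aryl migrates in preference to methyl, which should give pakyonol O-acetate F3. Methanolysis (K2CO3, MeOH) rejoins the route at 14.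

Step 1. Coupling at the bromide flanked by the methoxy group may be sluggish. Hydrodebromination and ester cleavage may then compete at the temperature required. The fallback sets out from phenol 1 and replaces the aryl halide partner by an arylboron partner in an oxidative coupling at room temperature. This is a Chan–Lam coupling of 1 with commercial (5-formyl-2-methoxyphenyl)boronic acid (Cu(OAc)2, pyridine, 4 Å molecular sieves, CH2Cl2, air, rt), and it comes back to the route at 3. No compound outside the list is made on this way (F0).

**Further compounds**
F1 | step 9 | racemic macrocyclic 1-arylethanol (CH(OH)CH3 at C3 of ring C) | COc1ccc2cc1Oc1ccc(cc1)CCc1ccc(c(C(C)O)c1)Oc1cccc(c1)CC2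
F2 | step 9 | macrocyclic aryl methyl ketone (acetyl at C3 of ring C) | COc1ccc2cc1Oc1ccc(cc1)CCc1ccc(c(C(C)=O)c1)Oc1cccc(c1)CC2
F3 | step 9 | pakyonol O-acetate | COc1ccc2cc1Oc1ccc(cc1)CCc1ccc(c(OC(C)=O)c1)Oc1cccc(c1)CC2
F0 | step 1 | none | none
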